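**Plan**

1. Retrosynthesis: the two aryl O–CH2OMe bonds are cut first. The dienone ring is then cut at its two C–C bonds C1'–C2' and C5'–C6' into a C2 unit (an ethynyl group on the methide carbon C7) and the C4–O unit of a 1-methoxy-3-silyloxybutadiene. Further cuts are the carbinol C7–OH bond, C7–C≡CH, the biaryl bond, the aryl–alkyne bond and the C7–arene bond.
2. Forward: the tetrasubstituted benzene (from 2-bromo-4-chlorotoluene) and three para-oxygenated benzene rings are bought. Ortho-lithiation/aldehyde addition, oxidation, Sonogashira coupling, Suzuki coupling and acetylide addition assemble a 4-hydroxyphenyl propargylic alcohol. The dienone ring is the only ring that is built, and it is closed last.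
3. Enabling feature: C7 carries two para-oxygenated six-membered rings that are interchanged by an O-to-O proton shift (a fuchsone). With the bought ring in its quinone methide form, an ethynyl group on C7 is a vinylogous ynone whose terminal carbon is the 1,8-acceptor. Its two carbons plus the four diene carbons give the second ring with oxygen para to C7.
4. Stereochemistry: the target has no stereogenic element. The racemic carbinol centres of 3, 9 and 10 and the CH(OMe) centre of cycloadduct 13 are all erased.

Key step: step 7

Remark: compounds 1, 2, 5, 7 and 11 are taken as catalogue compounds; "Ar" denotes the 4'-(methoxymethoxy)-3-{[4-(methoxymethoxy)phenyl]ethynyl}-4-methyl-[1,1'-biphenyl]-2-yl group.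

**Step 1**
Reactants: 1 2-bromo-4-chloro-1-methylbenzene; 2 4-(tert-butyldimethylsilyloxy)benzaldehyde
Product: 3 (2-bromo-6-chloro-3-methylphenyl)[4-(tert-butyldimethylsilyloxy)phenyl]methanol (racemic)
Conditions: LDA (1.1 equiv), THF, −78 °C; then 2, −78 → −40 °C; aq. NH4Cl
Reagents that add atoms: none
Why: Directed ortho-lithiation at the C–H flanked by Br and Cl (the most acidic site, and already the thermodynamically preferred anion, so no halogen dance is expected at −78 °C), then 1,2-addition to the aldehyde; the carbinol centre is racemic and is removed in step 2.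

**Step 2**
Reactants: 3 (2-bromo-6-chloro-3-methylphenyl)[4-(tert-butyldimethylsilyloxy)phenyl]methanol
Product: 4 (2-bromo-6-chloro-3-methylphenyl)[4-(tert-butyldimethylsilyloxy)phenyl]methanone
Conditions: Dess–Martin periodinane (1.3 equiv), CH2Cl2, 0 → 25 °C
Reagents that add atoms: none
Why: Dess–Martin oxidation of a hindered benzhydrol to the diaryl ketone; the aryl silyl ether and both halides are inert.

**Step 3**
Reactants: 4 (2-bromo-6-chloro-3-methylphenyl)[4-(tert-butyldimethylsilyloxy)phenyl]methanone; 5 1-ethynyl-4-(methoxymethoxy)benzene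
Product: 6 [6-chloro-2-{[4-(methoxymethoxy)phenyl]ethynyl}-3-methylphenyl][4-(tert-butyldimethylsilyloxy)phenyl]methanone
Conditions: Pd(PhCN)2Cl2 (3 mol %), t-Bu3P·HBF4 (6 mol %), CuI (3 mol %), i-Pr2NH, 1,4-dioxane, 25 → 45 °C
Reagents that add atoms: none
Why: Sonogashira coupling; oxidative addition should occur at the C–Br bond (activated by the ortho acyl group) and not at C–Cl, and the bulky electron-rich phosphine is chosen for the doubly ortho-substituted bromide.

**Step 4**
Reactants: 6 [6-chloro-2-{[4-(methoxymethoxy)phenyl]ethynyl}-3-methylphenyl][4-(tert-butyldimethylsilyloxy)phenyl]methanone; 7 4-(methoxymethoxy)phenylboronic acid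
Product: 8 (Ar)[4-(tert-butyldimethylsilyloxy)phenyl]methanone
Conditions: Pd(OAc)2 (3 mol %), SPhos (6 mol %), anhydrous K3PO4, PhMe, 90 °C
Reagents that add atoms: none
Why: Suzuki–Miyaura coupling of the ortho-acyl aryl chloride with a dialkylbiarylphosphine ligand; anhydrous phosphate in toluene is chosen to spare the base-labile aryl silyl ether, and the internal alkyne and the MOM ethers are inert.

**Step 5**
Reactants: 8 (Ar)[4-(tert-butyldimethylsilyloxy)phenyl]methanone
Product: 9 1-(Ar)-1-[4-(tert-butyldimethylsilyloxy)phenyl]prop-2-yn-1-ol (racemic)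
Conditions: HC≡CMgBr (0.5 M in THF, 3 equiv), THF, 0 → 25 °C; aq. NH4Cl
Reagents that add atoms: ethynylmagnesium bromide, C#C[Mg]Br
Why: Grignard 1,2-addition of the smallest carbon nucleophile to the non-enolizable, doubly ortho-substituted diaryl ketone, kept cold so that the alkoxide does not add to the neighbouring alkyne; the new carbinol centre is racemic and becomes sp2 in step 7.

**Step 6**
Reactants: 9 1-(Ar)-1-[4-(tert-butyldimethylsilyloxy)phenyl]prop-2-yn-1-ol
Product: 10 4-[1-hydroxy-1-(Ar)prop-2-yn-1-yl]phenol (racemic)
Conditions: TBAF (1.1 equiv), AcOH (1.1 equiv), THF, 0 °C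
Reagents that add atoms: none
Why: Fluoride cleavage of the aryl silyl ether, buffered with acetic acid so that neither phenoxide nor tertiary alkoxide can add to the ortho alkyne; the MOM ethers and both alkynes are untouched.

**Step 7**
Reactants: 10 4-[1-hydroxy-1-(Ar)prop-2-yn-1-yl]phenol; 11 (E)-1-methoxy-3-(trimethylsilyloxy)buta-1,3-diene (Danishefsky's diene)
Product: 14 4-{(4-hydroxyphenyl)(Ar)methylidene}cyclohexa-2,5-dien-1-one (bis-MOM ether of selaginellin U), via ethynyl quinone methide 12 (not isolated), via cycloadduct 13 (not isolated)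
Conditions: (PhO)2P(O)OH (5 mol %), 4 Å MS, PhMe, 25 °C; then 2,6-lutidine (10 mol %), 11 (3 equiv), 80 °C; then 1 M HCl, THF, 0 °C
Reagents that add atoms: none
Why: Proposed new method: catalytic diphenyl phosphate ionizes the tertiary propargylic alcohol of 10 with assistance of the para-OH and the sieves take up the water, giving the 7-ethynyl p-quinone methide 12, a vinylogous ynone; 12 should then undergo a normal-electron-demand, asynchronous [4+2] cycloaddition with diene 11 (nucleophilic C4 of the diene to the alkyne terminus, C1 to the internal alkyne carbon), and loss of methanol and of the silyl group from 13 aromatizes the new six-membered ring to a 4-hydroxyphenyl ring on C7, which gives fuchsone 14, where a degenerate proton shift between the two oxygens lets the new ring be the dienone ring. The closest known reaction types are the cycloaddition/aromatization of 1-alkoxy-3-silyloxybutadienes with aryl ethynyl ketones to 4-hydroxyaryl ketones and the acid-catalysed in situ formation of alkynyl p-quinone methides from 4-hydroxyphenyl propargylic alcohols with 1,8-addition of nucleophiles; new is the quinone methide, in place of a carbonyl group, as the activating group of the dienophile. The ring is closed by an intermolecular [4+2] cycloaddition (C4 + C2, two C–C bonds) followed by aromatizing 1,4-elimination, and a stepwise 1,8-addition/ring closure through the phenolate-allene would give the same adduct. No stereocentre survives: the CH(OMe) centre of 13 forms as a racemate and is destroyed on aromatization. The step needs para regiochemistry, which the matched polarization of 11 and 12 secures (oxygen para to C7). It also needs chemoselectivity for the C7-ethynyl group: the diarylalkyne is electron-rich and not conjugated to the quinone methide (the tetrasubstituted arene is twisted out of its plane), the ring C=C bonds of 12 are β-substituted and cross-conjugated, and C7 is fully substituted and shielded against 1,6-addition.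

**Step 8**
Reactants: 14 4-{(4-hydroxyphenyl)(Ar)methylidene}cyclohexa-2,5-dien-1-one
Product: 15 selaginellin U
Conditions: 3 M aq. HCl, THF, 40 °C
Reagents that add atoms: none
Why: Acid hydrolysis of the two aryl MOM acetals; the fuchsone is only reversibly protonated to its triarylmethyl cation and returns on neutralization, and no alcohol solvent is used so that no carbinol ether can form.

**Compound list**

1 | 2-bromo-4-chloro-1-methylbenzene | Cc1ccc(Cl)cc1Br | starting material
2 | 4-(tert-butyldimethylsilyloxy)benzaldehyde | O=Cc1ccc(O[Si](C)(C)C(C)(C)C)cc1 | starting material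
3 | (2-bromo-6-chloro-3-methylphenyl)[4-(tert-butyldimethylsilyloxy)phenyl]methanol (racemic) | Cc1ccc(Cl)c(C(O)c2ccc(O[Si](C)(C)C(C)(C)C)cc2)c1Br | intermediate
4 | (2-bromo-6-chloro-3-methylphenyl)[4-(tert-butyldimethylsilyloxy)phenyl]methanone | Cc1ccc(Cl)c(C(=O)c2ccc(O[Si](C)(C)C(C)(C)C)cc2)c1Br | intermediate
5 | 1-ethynyl-4-(methoxymethoxy)benzene | C#Cc1ccc(OCOC)cc1 | starting material
6 | [6-chloro-2-{[4-(methoxymethoxy)phenyl]ethynyl}-3-methylphenyl][4-(tert-butyldimethylsilyloxy)phenyl]methanone | Cc1ccc(Cl)c(C(=O)c2ccc(O[Si](C)(C)C(C)(C)C)cc2)c1C#Cc1ccc(OCOC)cc1 | intermediate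
7 | 4-(methoxymethoxy)phenylboronic acid | COCOc1ccc(B(O)O)cc1 | starting material
8 | (Ar)[4-(tert-butyldimethylsilyloxy)phenyl]methanone | Cc1ccc(-c2ccc(OCOC)cc2)c(C(=O)c2ccc(O[Si](C)(C)C(C)(C)C)cc2)c1C#Cc1ccc(OCOC)cc1 | intermediate
9 | 1-(Ar)-1-[4-(tert-butyldimethylsilyloxy)phenyl]prop-2-yn-1-ol (racemic) | Cc1ccc(-c2ccc(OCOC)cc2)c(C(O)(C#C)c2ccc(O[Si](C)(C)C(C)(C)C)cc2)c1C#Cc1ccc(OCOC)cc1 | intermediate
10 | 4-[1-hydroxy-1-(Ar)prop-2-yn-1-yl]phenol (racemic) | Cc1ccc(-c2ccc(OCOC)cc2)c(C(O)(C#C)c2ccc(O)cc2)c1C#Cc1ccc(OCOC)cc1 | intermediate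
11 | (E)-1-methoxy-3-(trimethylsilyloxy)buta-1,3-diene (Danishefsky's diene) | CO/C=C/C(=C)O[Si](C)(C)C | starting material
12 | 4-[1-(Ar)prop-2-yn-1-ylidene]cyclohexa-2,5-dien-1-one (7-ethynyl p-quinone methide, not isolated) | Cc1ccc(-c2ccc(OCOC)cc2)c(C(C#C)=C2C=CC(=O)C=C2)c1C#Cc1ccc(OCOC)cc1 | intermediate
13 | 4-{(Ar)[6-methoxy-4-(trimethylsilyloxy)cyclohexa-1,4-dien-1-yl]methylidene}cyclohexa-2,5-dien-1-one (racemic cycloadduct, not isolated) | COC1C=C(O[Si](C)(C)C)CC=C1C(=C1C=CC(=O)C=C1)c1c(-c2ccc(OCOC)cc2)ccc(C)c1C#Cc1ccc(OCOC)cc1 | intermediate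
14 | 4-{(4-hydroxyphenyl)(Ar)methylidene}cyclohexa-2,5-dien-1-one (bis-MOM ether of selaginellin U) | Cc1ccc(-c2ccc(OCOC)cc2)c(C(=C2C=CC(=O)C=C2)c2ccc(O)cc2)c1C#Cc1ccc(OCOC)cc1 | intermediate
15 | selaginellin U | Cc1ccc(-c2ccc(O)cc2)c(C(=C2C=CC(=O)C=C2)c2ccc(O)cc2)c1C#Cc1ccc(O)cc1 | target

**Step count and risks**

Total step count: 8. Longest linear sequence: 8 (1 → 15).

Steps most likely to fail:

1. Step 7 (Proposed new method). During the dehydration, 10 may isomerize in a Meyer–Schuster sense or 12 may be hydrated at the alkyne terminus. Quinone methide 12 may also oligomerize, or the diene may add in a 1,8-sense and stop at a silyl-transferred allene without closing the ring. The fallback uses known chemistry and takes the ring from a bought arene instead of building it. It sets out from ketone 8. Addition of 4-(tert-butyldimethylsilyloxy)phenyllithium (from (4-bromophenoxy)(tert-butyl)dimethylsilane and n-BuLi, THF, −78 °C) should give the bis-silyl triarylcarbinol (Ar)bis[4-(tert-butyldimethylsilyloxy)phenyl]methanol F1. TBAF in THF followed by acetic acid should then remove both silyl groups and dehydrate the 4-hydroxytrityl alcohol, so that the route is rejoined at 14.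

2. Step 5. Addition to the hindered, electron-rich ketone may stay incomplete, or the magnesium alkoxide may cyclize onto the ortho alkyne on warming. The fallback sets out from 8 and replaces the free acetylide by a capped one delivered as an organocerium reagent. Lithium (trimethylsilyl)acetylide/CeCl3 in THF at −78 °C, which is more nucleophilic and less basic, should give the C-silylated carbinol 1-(Ar)-1-[4-(tert-butyldimethylsilyloxy)phenyl]-3-(trimethylsilyl)prop-2-yn-1-ol F2. A single fluoride treatment (TBAF/AcOH, THF, 0 °C) should then cleave the C–Si and the O–Si bond together, and the route is rejoined at 10.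

3. Step 3. Oxidative addition at the doubly flanked C–Br bond may be slow, so that copper-mediated homocoupling of alkyne 5 takes over. The fallback sets out from 4 and builds the diarylalkyne from the other end. A copper- and amine-free Stille coupling with tributyl(ethynyl)stannane (Pd(PPh3)4, PhMe, 90 °C) should give (6-chloro-2-ethynyl-3-methylphenyl)[4-(tert-butyldimethylsilyloxy)phenyl]methanone F3. Its unhindered terminal alkyne is then joined to 1-iodo-4-(methoxymethoxy)benzene by Sonogashira coupling (PdCl2(PPh3)2, CuI, Et3N, 25 °C), and the route is rejoined at 6.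

**Further compounds**

F1 | step 7 | (Ar)bis[4-(tert-butyldimethylsilyloxy)phenyl]methanol | Cc1ccc(-c2ccc(OCOC)cc2)c(C(O)(c2ccc(O[Si](C)(C)C(C)(C)C)cc2)c2ccc(O[Si](C)(C)C(C)(C)C)cc2)c1C#Cc1ccc(OCOC)cc1
F2 | step 5 | 1-(Ar)-1-[4-(tert-butyldimethylsilyloxy)phenyl]-3-(trimethylsilyl)prop-2-yn-1-ol (racemic) | Cc1ccc(-c2ccc(OCOC)cc2)c(C(O)(C#C[Si](C)(C)C)c2ccc(O[Si](C)(C)C(C)(C)C)cc2)c1C#Cc1ccc(OCOC)cc1
F3 | step 3 | (6-chloro-2-ethynyl-3-methylphenyl)[4-(tert-butyldimethylsilyloxy)phenyl]methanone | Cc1ccc(Cl)c(C(=O)c2ccc(O[Si](C)(C)C(C)(C)C)cc2)c1C#C
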